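## The problem

The target 17 is a stilbene trimer of two resveratrol units (A, C) and one oxyresveratrol unit (B). Labels used throughout: ring A1 (4-hydroxyphenyl) on C7a, and C8a bearing ring A2 (the free 3,5-dihydroxyphenyl); ring B1 (2,4-dihydroxyphenyl) on C7b, C8b (the CH2), and ring B2 (the central benzene, C9b to C14b); ring C1 (4-hydroxyphenyl) on C7c, and C8c bearing ring C2 (the resorcinol ring C9c to C14c). Ring B2 is pentasubstituted: two trans-2,3-diaryl-2,3-dihydrobenzofurans (O on C11b, C7a, C8a on C10b; O on C13b, C7c, C8c on C14b) flank C9b, and C9b–C8b–C7b–C10c–C9c–C8c–C14b close a seven-membered carbocycle, a 10,11-dihydro-5H-dibenzo[a,d]cycloheptene built from rings B2 and C2. The five stereocentres are (7aR,8aR,7bS,7cR,8cR); C8a and C8c cannot be epimerised and must be set absolutely, and once the C7b–C10c bond is cut they are related by a twofold axis through C12b and C9b, which makes rings A2 and C2 equivalent. C7a and C7c each lie between a 4-oxygenated ring and a phenolic oxygen of ring B2, so each C7–O bond is the closure of a para-quinone-methide-type cation and both centres can be relayed from C8 under thermodynamic control (trans). C7b is the awkward centre: read from the SMILES, H-7b is cis to H-8c on the seven-membered ring (ring B1 trans to H-8c), whereas closure of a C7b cation onto ring C2 is expected to put the aryl group pseudo-axial on the convex face, cis to H-8c; C7b should therefore receive hydrogen, not the aryl ring, last. The feature that makes the key step possible is threefold: C7b sits on ring B1 ortho and para to its two oxygens while C8b is unsubstituted (the footprint of an aryl alkyne polarised towards C7b), C10c is ortho and para to the oxygens on C11c and C13c, and C7a/C7c are quinone-methide carbons. Eight free phenols, two acid-labile benzylic C7–O bonds and four electron-rich rings exclude oxidants and strong acids late in the route.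

## Retrosynthesis

17 from 16. The bonds cut are C7b–H, C8b–H and the eight O–benzyl bonds; 16 is the octabenzyl ether with a C7b=C8b double bond in the seven-membered ring. This cut is preferred to cutting C7b–C10c at the same oxidation level (Alternative 1), which is expected to give the C7b epimer. Compound 16 has one stereocentre fewer and no free phenol. The forward reaction must add hydrogen to the convex face of the folded dibenzocycloheptene (the face of H-8c) and must not hydrogenolyse the C7–O bonds.

16 from 14 (key step). The bonds cut are C7b–C10c and the two C7–O bonds (O on C11b to C7a, O on C13b to C7c), by way of 15. Compound 14 has no ring other than benzene rings, is twofold-symmetric, and only its two C8 centres matter (the carbinol centres are erased). The forward reaction must close two dihydrobenzofurans trans and one seven-membered ring in the 7-endo sense; the choice between rings A2 and C2 is no issue because they are equivalent.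

14 from 12 and 10. The C7 carbinols come from the C7=CH–CH3 alkenes of 12 by oxidative cleavage and reduction. The C8a–C10b and C8c–C14b bonds come from two aromatic Claisen rearrangements of the bis(allyl aryl ether) 10 (through diphenol 11, trapped as diacetate 12). This cut puts both non-epimerisable centres under reagent control by 1,3-chirality transfer and places Ar″ on C7 from the start. The alkyne on C9b is slim during the rearrangement and inert to ozone and hydride. The forward reaction must migrate to C10b/C14b (not C12b) and transfer chirality through a chair transition state.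

10 from 9 and 5. The two aryl O–C bonds are cut; a double Mitsunobu reaction joins the resorcinol 9 with two molecules of the single chiral building block 5, with inversion. Using one alcohol twice means that its minor enantiomer ends mostly in a meso-type diastereomer (Horeau amplification), which is removed later.

5 from 4, 4 from 2 and 3, 2 from 1. The carbinol centre of 5 is the only stereocentre set by a catalyst (CBS reduction of enone 4). Enone 4 is the Knoevenagel-type condensation product of arylacetone 2 (from 1) with aldehyde 3.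

9 from 7 and 8, 7 from 6. The aryl–alkyne bond is cut (Sonogashira coupling of 8 with alkyne 7); 7 comes from aldehyde 6 by one-carbon homologation.

## Roads not taken

Alternative 1: The most obvious cut is C7b–C10c at the stilbene oxidation level. The forward key step protonates the (E)-stilbene A1 at C8b and lets ring C2 close on the C7b cation (the presumed biogenesis; A1 would come from oxidative cross-coupling of the three monomeric stilbenes, or from the present route with a stilbene in place of the alkyne). In that closure ring B1 should take the pseudo-axial site on the convex face to avoid the oxygen on C11c, which places it cis to H-8c, as in the closure of ε-viniferin-type stilbenes to ampelopsin B-type rings. The expected product is therefore A2, the C7b epimer of 17, and the reversibility of the alkylation of so electron-rich a ring points the same way. Oxidative cross-coupling also gives neither regio- nor enantiocontrol. The chosen plan keeps the same polarity (electrophilic C7b, nucleophilic C10c) one oxidation level higher, so that C7b stays trigonal and hydrogen arrives last.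

Alternative 2: Cut all four C–H bonds at C7/C8 and build both heterocycles flat: the tetraaryl benzodifuran A3 (double O-alkylation, double cyclodehydration, double C2-arylation), then hydrogenation. Syn delivery of hydrogen to the second furan from the face left free by the first gives the all-cis compound A4, in which the two rings have opposite absolute sense (meso-type), whereas 17 needs the twofold-symmetric array. In addition, no catalyst is established for enantioselective hydrogenation of 2,3-diarylbenzofurans. This route controls neither the relative nor the absolute configuration of C8a/C8c; the chosen plan sets both by reagent control from one carbinol.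

Alternative 3: Cut the C7–C8 bonds and form them by dirhodium-carbene C–H insertion: the bis(hydrazone) A5 is oxidised to the bis(diaryldiazomethane) and a chiral dirhodium tetracarboxylate inserts each carbene into the neighbouring OCH2Ar bond. Both ketones of the precursor are flanked by two ortho substituents, so hydrazone formation is the weak point. The 4,6-diaroylation of a 5-substituted resorcinol is itself a problem, the insertion gives cis rings that need a separate epimerisation, and C9b needs a later handle. The chosen plan is shorter and takes both C8 centres from one CBS reduction.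

Key step: step 9

Assumption: compounds 1, 3, 6 and 8 are taken as commercial; hydrogen is taken to add to the convex face of the folded dibenzocycloheptene 16, and the CBS reduction is taken to follow the usual large-group/small-group model with the 1,2-diarylvinyl group as the large group.

## Steps

Step 1
Reactants: 1 1-(4-hydroxyphenyl)propan-2-one
Product: 2 1-[4-(benzyloxy)phenyl]propan-2-one
Conditions: BnBr, K2CO3, acetone, reflux
Reagents that add atoms: benzyl bromide BrCc1ccccc1
Why: Williamson ether synthesis; the phenoxide is alkylated much faster than the ketone enolate under carbonate conditions.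

Step 2
Reactants: 2 1-[4-(benzyloxy)phenyl]propan-2-one; 3 3,5-bis(benzyloxy)benzaldehyde
Product: 4 (3E)-4-[3,5-bis(benzyloxy)phenyl]-3-[4-(benzyloxy)phenyl]but-3-en-2-one
Conditions: piperidine, AcOH (cat.), toluene, reflux, Dean–Stark
Reagents that add atoms: none
Why: Knoevenagel-type condensation at the more acidic benzylic methylene of the arylacetone; the thermodynamic E isomer (acetyl trans to the new aryl group) should predominate, which is the geometry the later rearrangement needs.

Step 3
Reactants: 4 (3E)-4-[3,5-bis(benzyloxy)phenyl]-3-[4-(benzyloxy)phenyl]but-3-en-2-one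
Product: 5 (2S,3E)-4-[3,5-bis(benzyloxy)phenyl]-3-[4-(benzyloxy)phenyl]but-3-en-2-ol
Conditions: (R)-2-methyl-CBS-oxazaborolidine (0.2 equiv), catecholborane, toluene, −78 °C
Reagents that add atoms: none
Why: CBS reduction of an α-substituted enone, 1,2-selective with catecholborane; with the diarylvinyl group as the large and methyl as the small substituent the (R)-catalyst should give the (S)-carbinol, the only stereocentre in the route set by a catalyst.

Step 4
Reactants: 6 2,4-bis(benzyloxy)benzaldehyde
Product: 7 2,4-bis(benzyloxy)-1-ethynylbenzene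
Conditions: dimethyl (1-diazo-2-oxopropyl)phosphonate, K2CO3, MeOH/THF, 25 °C
Reagents that add atoms: dimethyl (1-diazo-2-oxopropyl)phosphonate COP(=O)(OC)C(=[N+]=[N-])C(C)=O
Why: Ohira–Bestmann (Seyferth–Gilbert) homologation of an aryl aldehyde to the terminal alkyne under mild base.

Step 5
Reactants: 7 2,4-bis(benzyloxy)-1-ethynylbenzene; 8 5-iodobenzene-1,3-diol
Product: 9 5-{[2,4-bis(benzyloxy)phenyl]ethynyl}benzene-1,3-diol
Conditions: PdCl2(PPh3)2 (3 mol %), CuI (5 mol %), Et3N, THF, 25–50 °C
Reagents that add atoms: none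
Why: Sonogashira coupling of an aryl iodide with a terminal alkyne; free phenols are tolerated and the unhindered position is coupled before any crowding is built up.

Step 6
Reactants: 9 5-{[2,4-bis(benzyloxy)phenyl]ethynyl}benzene-1,3-diol; 5 (2S,3E)-4-[3,5-bis(benzyloxy)phenyl]-3-[4-(benzyloxy)phenyl]but-3-en-2-ol (2.3 equiv)
Product: 10 1-{[2,4-bis(benzyloxy)phenyl]ethynyl}-3,5-bis{[(2R,3E)-4-[3,5-bis(benzyloxy)phenyl]-3-[4-(benzyloxy)phenyl]but-3-en-2-yl]oxy}benzene
Conditions: PPh3, DIAD, THF, 0 to 25 °C
Reagents that add atoms: none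
Why: Double Mitsunobu etherification of the acidic resorcinol; SN2 displacement at the allylic carbinol carbon inverts it, so (S)-5 gives the (R,R)-bis-ether.

Step 7
Reactants: 10 1-{[2,4-bis(benzyloxy)phenyl]ethynyl}-3,5-bis{[(2R,3E)-4-[3,5-bis(benzyloxy)phenyl]-3-[4-(benzyloxy)phenyl]but-3-en-2-yl]oxy}benzene
Product: 12 5-{[2,4-bis(benzyloxy)phenyl]ethynyl}-4,6-bis{(1S,2Z)-1-[3,5-bis(benzyloxy)phenyl]-2-[4-(benzyloxy)phenyl]but-2-en-1-yl}-1,3-phenylene diacetate, via diphenol 11 (not isolated)
Conditions: PhNEt2, 185 °C, sealed tube; then Ac2O, DMAP, 25 °C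
Reagents that add atoms: acetic anhydride CC(=O)OC(C)=O
Why: Double aromatic Claisen rearrangement; each allyl group should migrate to the ortho carbon that is para to the other oxygen and next to the slim alkynyl group (C10b, C14b), as both meta substituents direct. A chair transition state with the methyl group equatorial and the E-alkene aryl group equatorial transfers the (R)-ether centre suprafacially to C8, giving the configuration that is (S) in 11/12 and becomes (R) once C7 carries oxygen, with the new alkene Z. Acetylation masks the phenols for the next step and allows the meso-type diastereomer that carries the minor enantiomer of 5 to be removed.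

Step 8
Reactants: 12 5-{[2,4-bis(benzyloxy)phenyl]ethynyl}-4,6-bis{(1S,2Z)-1-[3,5-bis(benzyloxy)phenyl]-2-[4-(benzyloxy)phenyl]but-2-en-1-yl}-1,3-phenylene diacetate
Product: 14 5-{[2,4-bis(benzyloxy)phenyl]ethynyl}-4,6-bis{(1R)-1-[3,5-bis(benzyloxy)phenyl]-2-[4-(benzyloxy)phenyl]-2-hydroxyethyl}benzene-1,3-diol (epimer mixture at both carbinol carbons), via diketone 13 (not isolated)
Conditions: O3, CH2Cl2/MeOH 3:1, −78 °C; NaBH4, −78 to 0 °C; K2CO3, MeOH, 25 °C
Reagents that add atoms: ozone O=[O+][O-]
Why: Ozonolysis of the two electron-rich trisubstituted alkenes (the diaryl alkyne reacts far more slowly), reduction of the ketones in the same flask and methanolysis of the acetates. The acetates keep the phenols from adding to the ketones (no benzofuran formation), and the acidic C8–H next to each ketone meets hydride at low temperature before it meets base. The configuration at the new carbinol carbons is irrelevant because it is erased in step 9.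

Step 9
Reactants: 14 5-{[2,4-bis(benzyloxy)phenyl]ethynyl}-4,6-bis{(1R)-1-[3,5-bis(benzyloxy)phenyl]-2-[4-(benzyloxy)phenyl]-2-hydroxyethyl}benzene-1,3-diol
Product: 16 octa-O-benzyl ether of (7aR,8aR,7cR,8cR)-7b,8b-didehydro-17 (5H-dibenzo[a,d]cycloheptene with the C7b=C8b double bond, both dihydrobenzofurans trans), via bis(dihydrobenzofuran) alkyne 15 (not isolated)
Conditions: TsOH·H2O (10 mol %), CH2Cl2, 25 °C; then 4 Å sieves, [(t-Bu)2(2-biphenylyl)P]Au(NCMe)SbF6 (5 mol %), 25–40 °C
Reagents that add atoms: none
Why: Acid-triggered SN1 cyclodehydration followed by gold-catalysed intramolecular alkyne hydroarylation in one flask. First, TsOH ionises each 4-(benzyloxy)benzylic carbinol of 14 to a para-quinone-methide-type cation at C7, which the ortho phenol oxygen (on C11b or C13b) traps in a 5-exo closure; the closure is reversible, so C7a and C7c should settle trans to the fixed C8a and C8c (all R) whatever the carbinol configuration was, and ring closure should outrun loss of the C8 proton. Second, the cationic gold complex binds the alkyne of 15, positive charge builds at C7b next to the 2,4-dioxygenated ring B1, and C10c of one resorcinol ring (ortho and para to its two oxygens) attacks C7b anti to gold in a 7-endo-dig closure; protodeauration leaves the ring double bond C7b=C8b of 16. The closest known reaction types are the acid cyclisation of 2-(2-aryl-2-hydroxyethyl)phenols to trans-2,3-diaryldihydrobenzofurans and the gold-catalysed hydroarylation of diaryl alkynes by electron-rich arenes to benzo-fused seven-membered rings; the proton-induced closure of ε-viniferin-type stilbenes is the biogenetic model. The step needs endo over 6-exo-dig attack (secured by the polarisation of the alkyne towards C7b) and C- over O-attack on the alkyne (the carbinols are consumed before gold is added and the phenol oxygens are by then ring oxygens); it needs no choice between the two resorcinol rings, which are equivalent by the twofold axis of 15, so the step desymmetrises without a selectivity issue. The only stereocentres it sets are C7a and C7c; C7b is left trigonal on purpose.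

Step 10
Reactants: 16 octa-O-benzyl ether of (7aR,8aR,7cR,8cR)-7b,8b-didehydro-17
Product: 17 target, (7aR,8aR,7bS,7cR,8cR)
Conditions: H2 (4 bar), 10% Pd/C, EtOAc/MeOH 1:1, 25 °C
Reagents that add atoms: none
Why: Heterogeneous syn-hydrogenation of the only C=C bond together with hydrogenolysis of the eight benzyl ethers. The dibenzocycloheptene is folded, rings B2 and C2 wall the concave face, and H-8c is pseudo-axial on the convex face because C7c is held in the plane of ring B2; hydrogen should add to the convex face, so the new H-7b is cis to H-8c, which is (7bS). This is the epimer that an aryl group arriving last would not give.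

## Compound list

1 | 1-(4-hydroxyphenyl)propan-2-one | CC(=O)Cc1ccc(O)cc1 | starting material
2 | 1-[4-(benzyloxy)phenyl]propan-2-one | CC(=O)Cc1ccc(OCc6ccccc6)cc1 | intermediate
3 | 3,5-bis(benzyloxy)benzaldehyde | O=Cc1cc(OCc6ccccc6)cc(OCc6ccccc6)c1 | starting material
4 | (3E)-4-[3,5-bis(benzyloxy)phenyl]-3-[4-(benzyloxy)phenyl]but-3-en-2-one | CC(=O)/C(c1ccc(OCc6ccccc6)cc1)=C/c1cc(OCc6ccccc6)cc(OCc6ccccc6)c1 | intermediate
5 | (2S,3E)-4-[3,5-bis(benzyloxy)phenyl]-3-[4-(benzyloxy)phenyl]but-3-en-2-ol | C[C@H](O)/C(c1ccc(OCc6ccccc6)cc1)=C/c1cc(OCc6ccccc6)cc(OCc6ccccc6)c1 | intermediate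
6 | 2,4-bis(benzyloxy)benzaldehyde | O=Cc1ccc(OCc6ccccc6)cc1OCc6ccccc6 | starting material
7 | 2,4-bis(benzyloxy)-1-ethynylbenzene | C#Cc1ccc(OCc6ccccc6)cc1OCc6ccccc6 | intermediate
8 | 5-iodobenzene-1,3-diol | Oc1cc(O)cc(I)c1 | starting material
9 | 5-{[2,4-bis(benzyloxy)phenyl]ethynyl}benzene-1,3-diol | Oc1cc(O)cc(C#Cc2ccc(OCc6ccccc6)cc2OCc6ccccc6)c1 | intermediate
10 | 1-{[2,4-bis(benzyloxy)phenyl]ethynyl}-3,5-bis{[(2R,3E)-4-[3,5-bis(benzyloxy)phenyl]-3-[4-(benzyloxy)phenyl]but-3-en-2-yl]oxy}benzene | c1(C#Cc2ccc(OCc6ccccc6)cc2OCc6ccccc6)cc(O[C@H](C)/C(c2ccc(OCc6ccccc6)cc2)=C/c2cc(OCc6ccccc6)cc(OCc6ccccc6)c2)cc(O[C@H](C)/C(c2ccc(OCc6ccccc6)cc2)=C/c2cc(OCc6ccccc6)cc(OCc6ccccc6)c2)c1 | intermediate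
11 | 5-{[2,4-bis(benzyloxy)phenyl]ethynyl}-4,6-bis{(1S,2Z)-1-[3,5-bis(benzyloxy)phenyl]-2-[4-(benzyloxy)phenyl]but-2-en-1-yl}benzene-1,3-diol | Oc1cc(O)c([C@@H](c2cc(OCc6ccccc6)cc(OCc6ccccc6)c2)/C(c2ccc(OCc6ccccc6)cc2)=C/C)c(C#Cc2ccc(OCc6ccccc6)cc2OCc6ccccc6)c1[C@@H](c1cc(OCc6ccccc6)cc(OCc6ccccc6)c1)/C(c1ccc(OCc6ccccc6)cc1)=C/C | intermediate (not isolated)
12 | diacetate of 11 | CC(=O)Oc1cc(OC(C)=O)c([C@@H](c2cc(OCc6ccccc6)cc(OCc6ccccc6)c2)/C(c2ccc(OCc6ccccc6)cc2)=C/C)c(C#Cc2ccc(OCc6ccccc6)cc2OCc6ccccc6)c1[C@@H](c1cc(OCc6ccccc6)cc(OCc6ccccc6)c1)/C(c1ccc(OCc6ccccc6)cc1)=C/C | intermediate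
13 | 5-{[2,4-bis(benzyloxy)phenyl]ethynyl}-4,6-bis{(1R)-1-[3,5-bis(benzyloxy)phenyl]-2-[4-(benzyloxy)phenyl]-2-oxoethyl}-1,3-phenylene diacetate | CC(=O)Oc1cc(OC(C)=O)c([C@@H](c2cc(OCc6ccccc6)cc(OCc6ccccc6)c2)C(=O)c2ccc(OCc6ccccc6)cc2)c(C#Cc2ccc(OCc6ccccc6)cc2OCc6ccccc6)c1[C@@H](c1cc(OCc6ccccc6)cc(OCc6ccccc6)c1)C(=O)c1ccc(OCc6ccccc6)cc1 | intermediate (not isolated)
14 | 5-{[2,4-bis(benzyloxy)phenyl]ethynyl}-4,6-bis{(1R)-1-[3,5-bis(benzyloxy)phenyl]-2-[4-(benzyloxy)phenyl]-2-hydroxyethyl}benzene-1,3-diol (carbinol carbons: epimer mixture, drawn without configuration) | Oc1cc(O)c([C@@H](c2cc(OCc6ccccc6)cc(OCc6ccccc6)c2)C(O)c2ccc(OCc6ccccc6)cc2)c(C#Cc2ccc(OCc6ccccc6)cc2OCc6ccccc6)c1[C@@H](c1cc(OCc6ccccc6)cc(OCc6ccccc6)c1)C(O)c1ccc(OCc6ccccc6)cc1 | intermediate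
15 | (2R,3R,5R,6R)-4-{[2,4-bis(benzyloxy)phenyl]ethynyl}-3,5-bis[3,5-bis(benzyloxy)phenyl]-2,6-bis[4-(benzyloxy)phenyl]-2,3,5,6-tetrahydrobenzo[1,2-b:5,4-b']difuran | C(#Cc1c2[C@@H](c3cc(OCc6ccccc6)cc(OCc6ccccc6)c3)[C@H](c3ccc(OCc6ccccc6)cc3)Oc2cc2O[C@@H](c3ccc(OCc6ccccc6)cc3)[C@H](c3cc(OCc6ccccc6)cc(OCc6ccccc6)c3)c12)c1ccc(OCc6ccccc6)cc1OCc6ccccc6 | intermediate (not isolated)
16 | octa-O-benzyl ether of (7aR,8aR,7cR,8cR)-7b,8b-didehydro-17 | c6ccccc6COc1ccc([C@@H]2Oc3cc4c5c(c3[C@H]2c2cc(OCc6ccccc6)cc(OCc6ccccc6)c2)C=C(c2ccc(OCc6ccccc6)cc2OCc6ccccc6)c2c(OCc6ccccc6)cc(OCc6ccccc6)cc2[C@H]5[C@H](c2ccc(OCc6ccccc6)cc2)O4)cc1 | intermediate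
17 | target, (7aR,8aR,7bS,7cR,8cR) | Oc1ccc([C@@H]2Oc3cc4c5c(c3[C@H]2c2cc(O)cc(O)c2)C[C@@H](c2ccc(O)cc2O)c2c(O)cc(O)cc2[C@H]5[C@H](c2ccc(O)cc2)O4)cc1 | target

## Step count and least certain steps

Total step count: 10. Longest linear sequence: 8 steps (steps 1, 2, 3, 6, 7, 8, 9, 10).

Step 9 (key step). Most likely failure: wrong regiochemistry in the gold stage, that is 6-exo-dig attack of C10c on C8b or hydration of the activated alkyne. The exo mode is geometrically as accessible as the endo mode and only the polarisation by ring B1 discriminates. Fallback, which changes the electrophile: it sets out from 15, isolated after the acid stage. Gold-catalysed hydration in wet dioxane puts the oxygen on C7b and gives the benzyl aryl ketone F1. Cyclodehydration of F1 with Bi(OTf)3 in dichloroethane lets ring C2 add to the carbonyl carbon C7b, which can only form the seven-membered ring, and the tertiary benzylic alcohol loses water towards C8b. The sequence comes back to the route at 16.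

Step 10. Most likely failure: poor facial selectivity or a stalled reduction, because ring A2 on C8a leans over the convex face near C8b and the alkene is triaryl-substituted; prolonged exposure also risks hydrogenolysis of the benzylic C7–O bonds. Fallback, reagent control in place of substrate control: it sets out from 16. Homogeneous hydrogenation with [Ir(cod)(t-Bu-PHOX)][B(3,5-(CF3)2C6H3)4] (both ligand antipodes are available and benzyl ethers are untouched) gives the octa-O-benzyl ether of 17, F2. A short hydrogenolysis of F2 over Pd(OH)2/C then comes back to the route at 17.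

Step 7. Most likely failure: loss of regiocontrol in the second rearrangement (migration to C12b between the two oxygens) and partial loss of chirality transfer through ionisation of the doubly activated allyl aryl ether at 185 °C. Fallback, stepwise in place of two-directional: it sets out from 9. Mitsunobu reaction with one equivalent of 5 gives the mono-ether F3. Its rearrangement, now steered by a free meta hydroxyl group, gives the mono-allyl diphenol F4. The less hindered hydroxyl group of F4 is etherified with 5 to give F5, and rearrangement of F5 comes back to the route at 11.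

Step 6. Most likely failure: SN2′ attack, elimination to the diene or partial racemisation through the allyl cation, because the carbinol is secondary, allylic and next to a 1,1-disubstituted alkene carbon. Fallback, forming the aryl–oxygen bond in place of the alkyl–oxygen bond: it sets out from 4. CBS reduction with the (S)-catalyst gives the enantiomeric alcohol F6. Coupling of F6 with 1-bromo-3,5-diiodobenzene (CuI, 3,4,7,8-tetramethyl-1,10-phenanthroline, Cs2CO3, toluene, 100 °C) leaves the carbinol configuration untouched and gives the aryl bromide F7. Sonogashira coupling of F7 with 7 comes back to the route at 10.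

## Further compounds

F1 | step 9 | 1-[2,4-bis(benzyloxy)phenyl]-2-{(2R,3R,5R,6R)-3,5-bis[3,5-bis(benzyloxy)phenyl]-2,6-bis[4-(benzyloxy)phenyl]-2,3,5,6-tetrahydrobenzo[1,2-b:5,4-b']difuran-4-yl}ethan-1-one | O=C(Cc1c2[C@@H](c3cc(OCc6ccccc6)cc(OCc6ccccc6)c3)[C@H](c3ccc(OCc6ccccc6)cc3)Oc2cc2O[C@@H](c3ccc(OCc6ccccc6)cc3)[C@H](c3cc(OCc6ccccc6)cc(OCc6ccccc6)c3)c12)c1ccc(OCc6ccccc6)cc1OCc6ccccc6
F2 | step 10 | octa-O-benzyl ether of 17 | c6ccccc6COc1ccc([C@@H]2Oc3cc4c5c(c3[C@H]2c2cc(OCc6ccccc6)cc(OCc6ccccc6)c2)C[C@@H](c2ccc(OCc6ccccc6)cc2OCc6ccccc6)c2c(OCc6ccccc6)cc(OCc6ccccc6)cc2[C@H]5[C@H](c2ccc(OCc6ccccc6)cc2)O4)cc1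
F3 | step 7 | 3-{[(2R,3E)-4-[3,5-bis(benzyloxy)phenyl]-3-[4-(benzyloxy)phenyl]but-3-en-2-yl]oxy}-5-{[2,4-bis(benzyloxy)phenyl]ethynyl}phenol | Oc1cc(O[C@H](C)/C(c2ccc(OCc6ccccc6)cc2)=C/c2cc(OCc6ccccc6)cc(OCc6ccccc6)c2)cc(C#Cc2ccc(OCc6ccccc6)cc2OCc6ccccc6)c1
F4 | step 7 | 5-{[2,4-bis(benzyloxy)phenyl]ethynyl}-4-{(1S,2Z)-1-[3,5-bis(benzyloxy)phenyl]-2-[4-(benzyloxy)phenyl]but-2-en-1-yl}benzene-1,3-diol | Oc1cc(O)c([C@@H](c2cc(OCc6ccccc6)cc(OCc6ccccc6)c2)/C(c2ccc(OCc6ccccc6)cc2)=C/C)c(C#Cc2ccc(OCc6ccccc6)cc2OCc6ccccc6)c1
F5 | step 7 | 5-{[(2R,3E)-4-[3,5-bis(benzyloxy)phenyl]-3-[4-(benzyloxy)phenyl]but-3-en-2-yl]oxy}-3-{[2,4-bis(benzyloxy)phenyl]ethynyl}-2-{(1S,2Z)-1-[3,5-bis(benzyloxy)phenyl]-2-[4-(benzyloxy)phenyl]but-2-en-1-yl}phenol | O([C@H](C)/C(c1ccc(OCc6ccccc6)cc1)=C/c1cc(OCc6ccccc6)cc(OCc6ccccc6)c1)c1cc(O)c([C@@H](c2cc(OCc6ccccc6)cc(OCc6ccccc6)c2)/C(c2ccc(OCc6ccccc6)cc2)=C/C)c(C#Cc2ccc(OCc6ccccc6)cc2OCc6ccccc6)c1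
F6 | step 6 | (2R,3E)-4-[3,5-bis(benzyloxy)phenyl]-3-[4-(benzyloxy)phenyl]but-3-en-2-ol | C[C@@H](O)/C(c1ccc(OCc6ccccc6)cc1)=C/c1cc(OCc6ccccc6)cc(OCc6ccccc6)c1
F7 | step 6 | 1-bromo-3,5-bis{[(2R,3E)-4-[3,5-bis(benzyloxy)phenyl]-3-[4-(benzyloxy)phenyl]but-3-en-2-yl]oxy}benzene | Brc1cc(O[C@H](C)/C(c2ccc(OCc6ccccc6)cc2)=C/c2cc(OCc6ccccc6)cc(OCc6ccccc6)c2)cc(O[C@H](C)/C(c2ccc(OCc6ccccc6)cc2)=C/c2cc(OCc6ccccc6)cc(OCc6ccccc6)c2)c1
A1 | alternative 1 | (E)-stilbene with two trans-(R,R)-dihydrobenzofurans on ring B2, all phenols free | Oc1ccc(/C=C/c2c3[C@@H](c4cc(O)cc(O)c4)[C@H](c4ccc(O)cc4)Oc3cc3O[C@@H](c4ccc(O)cc4)[C@H](c4cc(O)cc(O)c4)c23)c(O)c1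
A2 | alternative 1 | C7b epimer of 17, (7aR,8aR,7bR,7cR,8cR) | Oc1ccc([C@@H]2Oc3cc4c5c(c3[C@H]2c2cc(O)cc(O)c2)C[C@H](c2ccc(O)cc2O)c2c(O)cc(O)cc2[C@H]5[C@H](c2ccc(O)cc2)O4)cc1
A3 | alternative 2 | methyl 3,5-bis(3,5-dimethoxyphenyl)-2,6-bis(4-methoxyphenyl)benzo[1,2-b:5,4-b']difuran-4-carboxylate | COC(=O)c1c2c(-c3cc(OC)cc(OC)c3)c(-c3ccc(OC)cc3)oc2cc2oc(-c3ccc(OC)cc3)c(-c3cc(OC)cc(OC)c3)c12
A4 | alternative 2 | methyl (2S,3R,5S,6R)-3,5-bis(3,5-dimethoxyphenyl)-2,6-bis(4-methoxyphenyl)-2,3,5,6-tetrahydrobenzo[1,2-b:5,4-b']difuran-4-carboxylate (all-cis, meso-type) | COC(=O)c1c2[C@@H](c3cc(OC)cc(OC)c3)[C@@H](c3ccc(OC)cc3)Oc2cc2O[C@@H](c3ccc(OC)cc3)[C@@H](c3cc(OC)cc(OC)c3)c12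
A5 | alternative 3 | 1,1'-(2-bromo-4,6-bis{[4-(benzyloxy)phenyl]methoxy}-1,3-phenylene)bis{[3,5-bis(benzyloxy)phenyl]methanone} dihydrazone | NN=C(c1cc(OCc6ccccc6)cc(OCc6ccccc6)c1)c1c(OCc2ccc(OCc6ccccc6)cc2)cc(OCc2ccc(OCc6ccccc6)cc2)c(C(=NN)c2cc(OCc6ccccc6)cc(OCc6ccccc6)c2)c1Br
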